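Halimane numbering is used (ring A: C1–C5, C10; ring B: C5–C10; side chain C11–C15 on C9). Everything rests on making C11–C12 as a homoenolate alkylation. C11 is β to the ring-fusion sp2 carbon C10 and hangs on quaternary C9, so ring B is stored as fused cyclopropanol 5, whose three-membered ring is C9–C10–C11. Nickel-catalysed, strain-releasing cleavage of C10–C11 and capture of the primary C12 radical from redox-active ester 7 (C13 from a purchased enantiopure half-ester) attach the whole side chain and unveil the C10 ketone in one operation. Ring A follows by triflate vinylation and a catalyst-controlled Diels–Alder reaction with methacrolein.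

Key step: step 4

Assumption: the (S)-half-ester 6 of 3-methylglutaric acid is treated as a purchasable compound, since both antipodes of this half-ester are catalogued.

**Step 1**
Reactants: 1 2-methylcyclohex-2-en-1-one
Product: 3 (R)-2,3-dimethyl-1-(trimethylsilyloxy)cyclohex-1-ene, via aluminium enolate 2 (not isolated)
Conditions: Me3Al (1.5 equiv), CuTC (2 mol %), BINOL-derived phosphoramidite ligand (4 mol %, antipode giving the 3R product), Et2O, −30 °C; then TMSOTf, −30 → 0 °C
Reagents that add atoms: trimethylaluminium C[Al](C)C; trimethylsilyl triflate C[Si](C)(C)OS(=O)(=O)C(F)(F)F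
Why: Copper-catalysed asymmetric conjugate addition places the C8 methyl under ligand control (C8 = R), and O-silylation of the regiodefined aluminium enolate gives the tetrasubstituted silyl enol ether.

**Step 2**
Reactants: 3 (R)-2,3-dimethyl-1-(trimethylsilyloxy)cyclohex-1-ene
Product: 5 (1R,5R,6S)-5,6-dimethylbicyclo[4.1.0]heptan-1-ol, via silyloxycyclopropane 4 (not isolated)
Conditions: Et2Zn (2 equiv), CH2I2 (2 equiv), CH2Cl2, 0 °C → rt; then K2CO3 (cat.), MeOH, 0 °C
Reagents that add atoms: diiodomethane ICI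
Why: Simmons–Smith cyclopropanation of the electron-rich enol ether should occur anti to the C8 methyl, which A(1,2) strain with the vinylic methyl holds pseudoaxial, so C11 enters trans to it (sets C9 and C10); mild methanolysis then frees the cyclopropanol.

**Step 3**
Reactants: 6 (S)-5-methoxy-3-methyl-5-oxopentanoic acid
Product: 7 1-(1,3-dioxoisoindolin-2-yl) 5-methyl (R)-3-methylpentanedioate
Conditions: N-hydroxyphthalimide, N,N′-diisopropylcarbodiimide, DMAP (cat.), CH2Cl2, rt
Reagents that add atoms: N-hydroxyphthalimide O=C1N(O)C(=O)c2ccccc12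
Why: Steglich-type esterification gives the redox-active ester; C13 is β to the activated carboxyl and is not touched (the descriptor changes only through CIP priorities).

**Step 4 (key step)**
Reactants: 5 (1R,5R,6S)-5,6-dimethylbicyclo[4.1.0]heptan-1-ol; 7 1-(1,3-dioxoisoindolin-2-yl) 5-methyl (R)-3-methylpentanedioate
Product: 8 methyl (3S)-5-[(1S,2R)-1,2-dimethyl-6-oxocyclohexyl]-3-methylpentanoate
Conditions: NiCl2·glyme (10 mol %), 4,4′-di-tert-butyl-2,2′-bipyridine (12 mol %), Et3N (2 equiv), 5 (1.5 equiv), DMA, 25 °C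
Reagents that add atoms: none
Why: The nickel(II) alkoxide of 5 undergoes two-electron β-carbon elimination of the strained external C10–C11 bond to a C11–Ni homoenolate (C10 becomes the ketone), while low-valent nickel reduces 7 by single-electron transfer so that loss of CO2 and phthalimide leaves the primary C12 radical; radical capture at nickel and reductive elimination form C11–C12. The closest known reaction type is the nickel-catalysed β-alkylation of cyclopropanol-derived homoenolates by N-hydroxyphthalimide esters, a decarboxylative C(sp3)–C(sp3) coupling. No ring is closed; the cyclopropane is opened and its strain drives the C–C cleavage. No stereocentre is formed: C8 and C9 are carried over from 5 and C13, one carbon away from the radical centre, comes unchanged from 6. The step needs cleavage of C10–C11 and not of the internal C9–C10 bond, which the preference of alkoxide β-carbon elimination for the less substituted CH2 carbon should secure, and it needs cross- over homo-coupling, which the radical/organonickel pairing provides; quaternary C9 also removes every β-hydrogen, so the homoenolate cannot collapse to an enone.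

**Step 5**
Reactants: 8 methyl (3S)-5-[(1S,2R)-1,2-dimethyl-6-oxocyclohexyl]-3-methylpentanoate
Product: 10 methyl (3S)-5-[(1S,6R)-1,6-dimethyl-2-{[(trifluoromethyl)sulfonyl]oxy}cyclohex-2-en-1-yl]-3-methylpentanoate, via potassium enolate 9 (not isolated)
Conditions: KHMDS (1.05 equiv), THF, −78 °C; then PhNTf2, −78 → 0 °C
Reagents that add atoms: N-phenylbis(trifluoromethanesulfonimide) O=S(=O)(N(c1ccccc1)S(=O)(=O)C(F)(F)F)C(F)(F)F; KHMDS C[Si](C)(C)[N-][Si](C)(C)C.[K+] (potassium in 9 only)
Why: Only C5 can enolise because C9 is quaternary, and the ketone is deprotonated in preference to the less acidic side-chain ester, so O-triflation gives the C5=C10 enol triflate regiospecifically.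

**Step 6**
Reactants: 10 methyl (3S)-5-[(1S,6R)-1,6-dimethyl-2-{[(trifluoromethyl)sulfonyl]oxy}cyclohex-2-en-1-yl]-3-methylpentanoate
Product: 11 methyl (3S)-5-[(1S,6R)-2-ethenyl-1,6-dimethylcyclohex-2-en-1-yl]-3-methylpentanoate
Conditions: tributyl(vinyl)stannane, Pd(PPh3)4 (5 mol %), LiCl (3 equiv), THF, 65 °C
Reagents that add atoms: tributyl(vinyl)stannane C=C[Sn](CCCC)(CCCC)CCCC
Why: Stille coupling of the enol triflate installs C1–C2 as a vinyl group under neutral conditions that spare the ester and gives the 1-vinylcyclohexene diene.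

**Step 7**
Reactants: 11 methyl (3S)-5-[(1S,6R)-2-ethenyl-1,6-dimethylcyclohex-2-en-1-yl]-3-methylpentanoate
Product: 13 (3S)-5-[(1S,6R)-2-ethenyl-1,6-dimethylcyclohex-2-en-1-yl]-3-methylpentyl acetate, via aluminium alkoxide 12 (not isolated)
Conditions: DIBAL-H (2.5 equiv), CH2Cl2, −78 → 0 °C; then pyridine, DMAP, Ac2O, 0 °C → rt
Reagents that add atoms: acetic anhydride CC(=O)OC(C)=O; DIBAL-H CC(C)C[AlH]CC(C)C (aluminium in 12 only)
Why: Hydride reduction of the only carbonyl group to the primary aluminium alkoxide and its in situ O-acylation turn the C15 ester into the acetate before a second ester exists in the molecule.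

**Step 8**
Reactants: 13 (3S)-5-[(1S,6R)-2-ethenyl-1,6-dimethylcyclohex-2-en-1-yl]-3-methylpentyl acetate; 14 methacrolein
Product: 15 (1S,5S,6R,8aR)-5-[(3S)-5-acetoxy-3-methylpentyl]-1,5,6-trimethyl-1,2,3,5,6,7,8,8a-octahydronaphthalene-1-carbaldehyde
Conditions: 14 (3 equiv), B-o-tolyl oxazaborolidinium triflimide from α,α-diphenylprolinol (20 mol %; the antipode that shields the Cα-Si face of the bound enal), CH2Cl2, −78 → −40 °C
Reagents that add atoms: none
Why: In this Lewis-acid-catalysed asymmetric Diels–Alder reaction the enal β-carbon (C3) should bond to the free terminus C2 and Cα (C4) to the substituted terminus C5 ("ortho" orientation), the endo formyl group ends trans to H5, and addition to the exposed Cα-Re face fixes C4 (S) and with it C5 (R), the diene reacting on the face anti to the C9 methyl.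

**Step 9**
Reactants: 15 (1S,5S,6R,8aR)-5-[(3S)-5-acetoxy-3-methylpentyl]-1,5,6-trimethyl-1,2,3,5,6,7,8,8a-octahydronaphthalene-1-carbaldehyde
Product: 16 (1S,5S,6R,8aR)-5-[(3S)-5-acetoxy-3-methylpentyl]-1,5,6-trimethyl-1,2,3,5,6,7,8,8a-octahydronaphthalene-1-carboxylic acid
Conditions: NaClO2, NaH2PO4, 2-methyl-2-butene, t-BuOH/H2O, 0 °C → rt
Reagents that add atoms: sodium chlorite [Na+].[O-]Cl=O
Why: Pinnick oxidation converts the hindered, non-enolisable aldehyde to the acid, while the scavenger protects the trisubstituted C1=C10 alkene and the acetate is untouched.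

**Step 10**
Reactants: 16 (1S,5S,6R,8aR)-5-[(3S)-5-acetoxy-3-methylpentyl]-1,5,6-trimethyl-1,2,3,5,6,7,8,8a-octahydronaphthalene-1-carboxylic acid
Product: 17 methyl (1S,5S,6R,8aR)-5-[(3S)-5-acetoxy-3-methylpentyl]-1,5,6-trimethyl-1,2,3,5,6,7,8,8a-octahydronaphthalene-1-carboxylate (target)
Conditions: TMSCHN2, MeOH/toluene (1:4), 0 °C → rt
Reagents that add atoms: (trimethylsilyl)diazomethane C[Si](C)(C)C=[N+]=[N-]
Why: O-Methylation of the carboxylic acid by the diazoalkane avoids acyl substitution at the neopentyl C4 carbonyl and leaves the acetate intact.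

**Compound list**
1 | 2-methylcyclohex-2-en-1-one | CC1=CCCCC1=O | starting material
2 | dimethylaluminium (R)-2,3-dimethylcyclohex-1-en-1-olate (not isolated) | C[Al](C)OC1=C(C)[C@H](C)CCC1 | intermediate
3 | (R)-2,3-dimethyl-1-(trimethylsilyloxy)cyclohex-1-ene | C[Si](C)(C)OC1=C(C)[C@H](C)CCC1 | intermediate
4 | (1R,5R,6S)-5,6-dimethyl-1-(trimethylsilyloxy)bicyclo[4.1.0]heptane (not isolated) | C[Si](C)(C)O[C@@]12CCC[C@@H](C)[C@]1(C)C2 | intermediate
5 | (1R,5R,6S)-5,6-dimethylbicyclo[4.1.0]heptan-1-ol (OH and both methyls on one face, cyclopropane CH2 on the other) | O[C@@]12CCC[C@@H](C)[C@]1(C)C2 | intermediate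
6 | (S)-5-methoxy-3-methyl-5-oxopentanoic acid | OC(=O)C[C@H](C)CC(=O)OC | starting material
7 | 1-(1,3-dioxoisoindolin-2-yl) 5-methyl (R)-3-methylpentanedioate | O=C(C[C@H](C)CC(=O)OC)ON1C(=O)c2ccccc2C1=O | intermediate
8 | methyl (3S)-5-[(1S,2R)-1,2-dimethyl-6-oxocyclohexyl]-3-methylpentanoate | O=C1CCC[C@@H](C)[C@]1(C)CC[C@H](C)CC(=O)OC | intermediate
9 | potassium (5R,6S)-6-[(3S)-5-methoxy-3-methyl-5-oxopentyl]-5,6-dimethylcyclohex-1-en-1-olate (not isolated) | [K+].[O-]C1=CCC[C@@H](C)[C@]1(C)CC[C@H](C)CC(=O)OC | intermediate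
10 | methyl (3S)-5-[(1S,6R)-1,6-dimethyl-2-{[(trifluoromethyl)sulfonyl]oxy}cyclohex-2-en-1-yl]-3-methylpentanoate | O=S(=O)(OC1=CCC[C@@H](C)[C@]1(C)CC[C@H](C)CC(=O)OC)C(F)(F)F | intermediate
11 | methyl (3S)-5-[(1S,6R)-2-ethenyl-1,6-dimethylcyclohex-2-en-1-yl]-3-methylpentanoate | C=CC1=CCC[C@@H](C)[C@]1(C)CC[C@H](C)CC(=O)OC | intermediate
12 | diisobutylaluminium (3S)-5-[(1S,6R)-2-ethenyl-1,6-dimethylcyclohex-2-en-1-yl]-3-methylpentan-1-olate (not isolated) | C=CC1=CCC[C@@H](C)[C@]1(C)CC[C@H](C)CCO[Al](CC(C)C)CC(C)C | intermediate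
13 | (3S)-5-[(1S,6R)-2-ethenyl-1,6-dimethylcyclohex-2-en-1-yl]-3-methylpentyl acetate | C=CC1=CCC[C@@H](C)[C@]1(C)CC[C@H](C)CCOC(C)=O | intermediate
14 | methacrolein (2-methylprop-2-enal) | CC(=C)C=O | starting material
15 | (1S,5S,6R,8aR)-5-[(3S)-5-acetoxy-3-methylpentyl]-1,5,6-trimethyl-1,2,3,5,6,7,8,8a-octahydronaphthalene-1-carbaldehyde | O=C[C@@]1(C)CCC=C2[C@H]1CC[C@@H](C)[C@]2(C)CC[C@H](C)CCOC(C)=O | intermediate
16 | (1S,5S,6R,8aR)-5-[(3S)-5-acetoxy-3-methylpentyl]-1,5,6-trimethyl-1,2,3,5,6,7,8,8a-octahydronaphthalene-1-carboxylic acid | OC(=O)[C@@]1(C)CCC=C2[C@H]1CC[C@@H](C)[C@]2(C)CC[C@H](C)CCOC(C)=O | intermediate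
17 | methyl (1S,5S,6R,8aR)-5-[(3S)-5-acetoxy-3-methylpentyl]-1,5,6-trimethyl-1,2,3,5,6,7,8,8a-octahydronaphthalene-1-carboxylate | COC(=O)[C@@]1(C)CCC=C2[C@H]1CC[C@@H](C)[C@]2(C)CC[C@H](C)CCOC(C)=O | target

Total step count: 10. Longest linear sequence: 9 steps (steps 1, 2 and 4–10, from 1).

**Steps most likely to fail**

Step 4 (key step). β-Carbon elimination at the crowded tertiary alkoxide may be slow, so that the ester-derived radical is lost to reduction or dimerisation. The ring may also open through the internal C9–C10 bond (ring expansion) or simply isomerise to the α-methyl ketone. The fallback is a two-electron alkyl–alkyl Negishi coupling that sets out from 5 and 6 and comes back at 8. Half-ester 6 is converted by iododecarboxylation (PhI(OAc)2, I2, hν) into methyl (R)-4-iodo-3-methylbutanoate F1. Cyclopropanol 5 is deprotonated with Et2Zn (0.5 equiv, THF/DMSO), and the zinc alkoxide ring-opens to bis{[(1S,2R)-1,2-dimethyl-6-oxocyclohexyl]methyl}zinc F2. Coupling of F2 with F1 (Ni(acac)2, 4-fluorostyrene, THF/NMP, −20 °C) should then give 8.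

Step 8. The two faces of the diene differ only by methyl against CH2R at C9, so facial discrimination rests wholly on the catalyst and may be poor on this hindered diene; erosion of the "ortho" orientation or of the endo preference is also possible. The fallback replaces the cycloaddition by a chirality-transferring Ireland–Claisen ring contraction; it sets out from triflate 10 and comes back at acid 16.
- Hydroboration of methyl 2-methylbut-3-enoate with 9-BBN gives methyl 4-(9-borabicyclo[3.3.1]nonan-9-yl)-2-methylbutanoate F3.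
- Carbonylative Suzuki–Miyaura coupling of F3 with 10 (CO 1 atm, Pd(PPh3)4, K3PO4) gives methyl (3S)-5-[(1S,6R)-2-(5-methoxy-4-methyl-5-oxopentanoyl)-1,6-dimethylcyclohex-2-en-1-yl]-3-methylpentanoate F4.
- CBS reduction ((S)-Me-CBS, BH3·SMe2) should give the (1R)-allylic alcohol F5, which lactonises (PPTS, toluene) to the 6-alkenyl-3-methyl-δ-lactone F6.
- Ireland–Claisen rearrangement (LDA 3 equiv, TMSCl/Et3N, THF, −78 °C; then toluene, 110 °C; aqueous work-up, which also returns the transiently silylated side-chain ester) must pass through a boat-like bicyclic transition state. It delivers C4 to the C5 face fixed by C1, with the carboxyl trans to H5, and gives the acid–ester F7.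
- LiBH4 reduces the C15 methyl ester beside the lithium carboxylate to the hydroxy acid F8, and acetylation (Ac2O, pyridine) gives 16.

Step 2. Carbenoid transfer to the tetrasubstituted enol ether may show incomplete facial selectivity, and the strained cyclopropanol may ring-open during desilylation. The fallback sets C9 by enolate alkylation instead; it sets out from 3 and comes back at 5. MeLi cleaves the silyl ether to lithium (R)-2,3-dimethylcyclohex-1-en-1-olate F9. Hydroxymethylation with monomeric formaldehyde, anti to the C8 methyl, gives (2R,3R)-2-(hydroxymethyl)-2,3-dimethylcyclohexan-1-one F10. Appel iodination (I2, PPh3, imidazole) gives (2S,3R)-2-(iodomethyl)-2,3-dimethylcyclohexan-1-one F11. SmI2 (THF) then closes the three-membered ring by reductive 1,3-cyclisation onto the ketone to return 5.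

**Further compounds**
F1 | step 4 | methyl (R)-4-iodo-3-methylbutanoate | IC[C@H](C)CC(=O)OC
F2 | step 4 | bis{[(1S,2R)-1,2-dimethyl-6-oxocyclohexyl]methyl}zinc | O=C1CCC[C@@H](C)[C@]1(C)C[Zn]C[C@@]1(C)[C@H](C)CCCC1=O
F3 | step 8 | methyl 4-(9-borabicyclo[3.3.1]nonan-9-yl)-2-methylbutanoate | COC(=O)C(C)CCB1C2CCCC1CCC2
F4 | step 8 | methyl (3S)-5-[(1S,6R)-2-(5-methoxy-4-methyl-5-oxopentanoyl)-1,6-dimethylcyclohex-2-en-1-yl]-3-methylpentanoate | COC(=O)C(C)CCC(=O)C1=CCC[C@@H](C)[C@]1(C)CC[C@H](C)CC(=O)OC
F5 | step 8 | methyl (3S)-5-[(1S,6R)-2-[(1R)-1-hydroxy-5-methoxy-4-methyl-5-oxopentyl]-1,6-dimethylcyclohex-2-en-1-yl]-3-methylpentanoate | COC(=O)C(C)CC[C@@H](O)C1=CCC[C@@H](C)[C@]1(C)CC[C@H](C)CC(=O)OC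
F6 | step 8 | methyl (3S)-5-[(1S,6R)-1,6-dimethyl-2-[(2R)-5-methyl-6-oxotetrahydro-2H-pyran-2-yl]cyclohex-2-en-1-yl]-3-methylpentanoate | O=C1O[C@H](CCC1C)C2=CCC[C@@H](C)[C@]2(C)CC[C@H](C)CC(=O)OC
F7 | step 8 | (1S,5S,6R,8aR)-5-[(3S)-5-methoxy-3-methyl-5-oxopentyl]-1,5,6-trimethyl-1,2,3,5,6,7,8,8a-octahydronaphthalene-1-carboxylic acid | OC(=O)[C@@]1(C)CCC=C2[C@H]1CC[C@@H](C)[C@]2(C)CC[C@H](C)CC(=O)OC
F8 | step 8 | (1S,5S,6R,8aR)-5-[(3S)-5-hydroxy-3-methylpentyl]-1,5,6-trimethyl-1,2,3,5,6,7,8,8a-octahydronaphthalene-1-carboxylic acid | OC(=O)[C@@]1(C)CCC=C2[C@H]1CC[C@@H](C)[C@]2(C)CC[C@H](C)CCO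
F9 | step 2 | lithium (R)-2,3-dimethylcyclohex-1-en-1-olate | [Li+].[O-]C1=C(C)[C@H](C)CCC1
F10 | step 2 | (2R,3R)-2-(hydroxymethyl)-2,3-dimethylcyclohexan-1-one | O=C1CCC[C@@H](C)[C@]1(C)CO
F11 | step 2 | (2S,3R)-2-(iodomethyl)-2,3-dimethylcyclohexan-1-one | O=C1CCC[C@@H](C)[C@]1(C)CI
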